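**Retrosynthetic overview**
1. Last disconnection: CO2 is stitched between C11 and C6. The enabling feature is the lactone oxygen on C6 lying anti to the free hydroxyl on C5, with C12 carried by the 1,1-disubstituted alkene carbon C11 on C7; this is the retron of a trans-5,6-epoxide opened 5-exo at C6 by a C11 carboxylate made from an alkenyl metal and CO2.
2. Ten-membered carbocycle: intramolecular Nozaki–Hiyama 2-bromoallylation (C6–C7), which also leaves the C11–Br handle and the C6-OH that closes the 5,6-epoxide as its mesylate.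
3. Three epoxides are set before ring closure under acyclic control: 1,10 (HO-2-directed peracid, A(1,3) strain), 4,15 (HO-3-directed vanadium, A(1,2) strain), 2,3 (HO-3 displaces the C2 mesylate).
4. Chain: Cram-chelate addition of an E-alkenyl metal (C7–C10 + C1, from (S)-epichlorohydrin) to a C2–C6 aldehyde cut from C2-symmetric L-arabitol (C3 and C5 from the chiral pool, C4=C15 by Wittig).
5. Ring order: 1,10-epoxide → 4,15-epoxide → 2,3-epoxide → carbocycle → 5,6-epoxide → γ-lactone.

Key step: step 30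

Remark: atom numbers in the names are those of the germacrane skeleton of the target (ring C1–C10; C14 = methyl on C10; C15 = CH2 of the spiro-epoxide on C4; C11/C12/C13 = α-carbon, carbonyl carbon and exo-methylene of the lactone). Configurations are carried by the SMILES.
Assumption: L-arabitol, (S)-epichlorohydrin, angelic acid and CO2 are the commercial starting materials; everything named only under Conditions is a commercial reagent.

**Step 1**
Reactants: 1 L-arabitol
Product: 2 1,2:4,5-di-O-isopropylidene-L-arabitol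
Conditions: 2-methoxypropene, TsOH (cat.), DMF, 0 °C
Reagents that add atoms: 2-methoxypropene, COC(C)=C
Why: kinetic acid-catalysed acetalisation should favour the two terminal dioxolanes, leaving only the central hydroxyl (future C4) free and keeping the C2 axis.

**Step 2**
Reactants: 2 1,2:4,5-di-O-isopropylidene-L-arabitol
Product: 3 bis[(4S)-2,2-dimethyl-1,3-dioxolan-4-yl]methanone
Conditions: Dess–Martin periodinane, NaHCO3, CH2Cl2, rt
Reagents that add atoms: none
Why: Dess–Martin oxidation of the lone secondary alcohol under buffered conditions should not epimerise the two α-stereocentres.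

**Step 3**
Reactants: 3 bis[(4S)-2,2-dimethyl-1,3-dioxolan-4-yl]methanone
Product: 4 (4R,4'R)-4,4'-(ethene-1,1-diyl)bis(2,2-dimethyl-1,3-dioxolane)
Conditions: Ph3PCH3Br, KOtBu, THF, 0 °C → rt
Reagents that add atoms: methyltriphenylphosphonium bromide, C[P+](c1ccccc1)(c1ccccc1)c1ccccc1.[Br-]
Why: Wittig methylenation installs C15; the non-stabilised ylide at low temperature should leave the dioxolane stereocentres (future C3 and C5) untouched.

**Step 4**
Reactants: 4 (4R,4'R)-4,4'-(ethene-1,1-diyl)bis(2,2-dimethyl-1,3-dioxolane)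
Product: 5 (2R)-3-[(4R)-2,2-dimethyl-1,3-dioxolan-4-yl]but-3-ene-1,2-diol
Conditions: 60% aq. AcOH, rt, to partial conversion; 4 recycled
Reagents that add atoms: none
Why: acetal hydrolysis; the two dioxolanes are homotopic, so cleaving either gives the same mono-diol and the arms are differentiated without a selectivity problem.

**Step 5**
Reactants: 5 (2R)-3-[(4R)-2,2-dimethyl-1,3-dioxolan-4-yl]but-3-ene-1,2-diol
Product: 7 primary 4-methoxybenzyl ether of 5 (6-OPMB; 5-OH), via stannylene acetal 6 (not isolated)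
Conditions: Bu2SnO, toluene, reflux (−H2O); then PMBCl, Bu4NI (cat.), DMF, 50 °C
Reagents that add atoms: 4-methoxybenzyl chloride, COc1ccc(CCl)cc1; dibutyltin oxide, CCCC[Sn](=O)CCCC (tin only in 6)
Why: stannylene-acetal O-alkylation activates the less hindered primary oxygen, so the PMB group goes on the future O-6.

**Step 6**
Reactants: 7 primary 4-methoxybenzyl ether of 5
Product: 8 TBS ether of 7 (5-OTBS; 6-OPMB; 2,3-acetonide)
Conditions: TBSOTf, 2,6-lutidine, CH2Cl2, −78 → 0 °C
Reagents that add atoms: tert-butyldimethylsilyl triflate, CC(C)(C)[Si](C)(C)OS(=O)(=O)C(F)(F)F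
Why: silyl triflate silylation of the hindered secondary allylic alcohol puts the fluoride-labile group on the future O-5.

**Step 7**
Reactants: 8 TBS ether of 7
Product: 10 2,3-O-(4-methoxybenzylidene) acetal (5-OTBS; 6-OPMB), via diol 9 (not isolated)
Conditions: PPTS, MeOH, rt; evaporate; then 4-MeOC6H4CH(OMe)2, PPTS, CH2Cl2, rt
Reagents that add atoms: 4-methoxybenzaldehyde dimethyl acetal, COC(OC)c1ccc(OC)cc1
Why: acid-catalysed transacetalisation (acetonide methanolysis, then benzylidene acetal formation) prepares the second arm for regioselective opening; the secondary TBS and the PMB ether should tolerate PPTS.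

**Step 8**
Reactants: 10 2,3-O-(4-methoxybenzylidene) acetal
Product: 11 (2R,4R)-4-(TBSO)-2,5-bis(PMBO)-3-methylenepentan-1-ol (germacrane C2-OH; 3-OPMB)
Conditions: DIBAL-H, CH2Cl2, −78 → 0 °C
Reagents that add atoms: none
Why: reductive opening of the benzylidene acetal: aluminium binds the less hindered primary oxygen and hydride reduces the oxocarbenium ion, leaving PMB on the secondary O-3 and freeing the primary alcohol.

**Step 9**
Reactants: 11 (2R,4R)-4-(TBSO)-2,5-bis(PMBO)-3-methylenepentan-1-ol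
Product: 12 (2R,4R)-4-(TBSO)-2,5-bis(PMBO)-3-methylenepentanal
Conditions: Dess–Martin periodinane, NaHCO3, CH2Cl2, 0 °C; used at once
Reagents that add atoms: none
Why: Dess–Martin oxidation gives the α-alkoxy aldehyde without epimerisation or migration of the β,γ-alkene.

**Step 10**
Reactants: 13 (S)-epichlorohydrin
Product: 14 (S)-1-chloro-5-(trimethylsilyl)pent-4-yn-2-ol
Conditions: TMS-acetylene, n-BuLi, THF, −78 °C; BF3·OEt2; then 13
Reagents that add atoms: (trimethylsilyl)acetylene, C#C[Si](C)(C)C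
Why: BF3-promoted alkynylation of the epoxide (Yamaguchi–Hirao type) occurs at the unsubstituted carbon, so the stereocentre (future C8) is not touched.

**Step 11**
Reactants: 14 (S)-1-chloro-5-(trimethylsilyl)pent-4-yn-2-ol
Product: 17 (S)-hex-1-en-5-yn-3-ol, via epoxide 15 (not isolated), via silylated enynol 16 (not isolated)
Conditions: Me3S+ I−, n-BuLi, THF, −20 °C → rt; then K2CO3, MeOH, rt
Reagents that add atoms: trimethylsulfonium iodide, C[S+](C)C.[I-]
Why: base closes the chlorohydrin to the terminal epoxide, dimethylsulfonium methylide (Corey–Chaykovsky reagent) opens it at CH2 and the betaine loses Me2S to give the allylic alcohol, and methanolysis removes the C-silyl group; the carbinol carbon is never a reacting centre.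

**Step 12**
Reactants: 17 (S)-hex-1-en-5-yn-3-ol
Product: 18 (S)-tert-butyl(hex-1-en-5-yn-3-yloxy)dimethylsilane
Conditions: TBSCl, imidazole, DMF, rt
Reagents that add atoms: tert-butyldimethylsilyl chloride, CC(C)(C)[Si](C)(C)Cl
Why: standard silylation protects the future O-8.

**Step 13**
Reactants: 18 (S)-tert-butyl(hex-1-en-5-yn-3-yloxy)dimethylsilane
Product: 20 (S,E)-tert-butyl[(6-iodo-5-methylhexa-1,5-dien-3-yl)oxy]dimethylsilane, via alkenylalane 19 (not isolated)
Conditions: Me3Al, Cp2ZrCl2 (cat.), CH2Cl2, 0 °C → rt; then I2, THF, −30 °C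
Reagents that add atoms: trimethylaluminium, C[Al](C)C; iodine, II
Why: Negishi zirconium-catalysed syn-carboalumination puts methyl (C14) on the internal and aluminium on the terminal alkyne carbon, and iodinolysis with retention gives the E-alkenyl iodide; the terminal alkene reacts far more slowly.

**Step 14**
Reactants: 20 (S,E)-alkenyl iodide; 12 (2R,4R)-4-(TBSO)-2,5-bis(PMBO)-3-methylenepentanal
Product: 22 C1–C2 coupled allylic alcohol (2-OH; 3-OPMB; 6-OPMB; 5-OTBS; 8-OTBS; 1(10)E- and 4(15)-alkenes; vinyl on C8), via alkenyllithium 21 (not isolated)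
Conditions: 20, t-BuLi, Et2O, −78 °C; then 12·MgBr2·OEt2, CH2Cl2, −78 °C
Reagents that add atoms: tert-butyllithium, [Li]C(C)(C)C (lithium only in 21)
Why: iodine–lithium exchange with retention of the E geometry, then Cram-chelate addition: magnesium bridges the aldehyde oxygen and the α-OPMB oxygen, so the nucleophile attacks anti to the C4 branch and sets C2 syn (threo) to O-3.

**Step 15**
Reactants: 22 C1–C2 coupled allylic alcohol
Product: 23 1,10-epoxy alcohol (2-OH)
Conditions: mCPBA, NaHCO3, CH2Cl2, 0 °C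
Reagents that add atoms: 3-chloroperoxybenzoic acid, OOC(=O)c1cccc(Cl)c1
Why: hydroxyl-directed (Henbest) peracid epoxidation: A(1,3) strain between the C2 substituents and the C14 methyl holds H-2 in the alkene plane, so oxygen is delivered to the face of HO-2 and sets C1 and C10 threo to it; the electron-rich trisubstituted alkene should react before the two others.

**Step 16**
Reactants: 23 1,10-epoxy alcohol
Product: 24 C2 mesylate
Conditions: MsCl, Et3N, CH2Cl2, 0 °C
Reagents that add atoms: methanesulfonyl chloride, CS(=O)(=O)Cl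
Why: sulfonylation turns O-2 into the leaving group for the later inversion at C2.

**Step 17**
Reactants: 24 C2 mesylate
Product: 25 3,6-diol (2-OMs; 1,10-epoxide)
Conditions: DDQ, CH2Cl2/pH 7 buffer, 0 °C
Reagents that add atoms: none
Why: oxidative PMB cleavage (hydride abstraction, then hydrolysis) frees O-3 and O-6 under neutral conditions that spare the epoxide, the mesylate and the silyl ethers.

**Step 18**
Reactants: 25 3,6-diol
Product: 26 1,10:4,15-diepoxide (3-OH; 2-OMs)
Conditions: VO(acac)2 (cat.), t-BuOOH, CH2Cl2, 0 °C → rt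
Reagents that add atoms: tert-butyl hydroperoxide, CC(C)(C)OO
Why: vanadium-catalysed allylic-alkoxide-directed epoxidation: A(1,2) strain between the C5 branch on the alkene and C2 places H-3 near the alkene plane, so oxygen is delivered erythro to HO-3 and sets C4; the terminal vinyl group has no directing hydroxyl, and the homoallylic HO-6 should direct much more slowly.

**Step 19**
Reactants: 26 1,10:4,15-diepoxide
Product: 27 1,10:2,3:4,15-triepoxide (6-OH; 5-OTBS; 8-OTBS; vinyl on C8)
Conditions: K2CO3, MeOH, 0 °C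
Reagents that add atoms: none
Why: intramolecular Williamson closure (3-exo-tet) with inversion at C2 turns the threo hydroxy mesylate into the cis-2,3-epoxide; mesylate displacement should outrun Payne equilibration.

**Step 20**
Reactants: 27 1,10:2,3:4,15-triepoxide
Product: 29 C7 aldehyde, via ozonide 28 (not isolated)
Conditions: O3, CH2Cl2, −78 °C; then PPh3, −78 °C → rt
Reagents that add atoms: ozone, [O-][O+]=O
Why: ozonolysis of the only remaining alkene with reductive work-up gives the α-silyloxy aldehyde at C7.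

**Step 21**
Reactants: 29 C7 aldehyde
Product: 30 ethyl (Z)-2-bromoenoate (C7=C11(Br)–C13O2Et)
Conditions: Ph3P=C(Br)CO2Et, CH2Cl2, rt
Reagents that add atoms: ethyl 2-bromo-2-(triphenylphosphoranylidene)acetate, CCOC(=O)C(Br)=P(c1ccccc1)(c1ccccc1)c1ccccc1
Why: Wittig olefination with the stabilised bromo-ylide builds C11 (with its bromine) and C13; the alkene geometry does not matter for the later allylmetal.

**Step 22**
Reactants: 30 ethyl (Z)-2-bromoenoate
Product: 31 2-bromoallylic alcohol (13-OH; 6-OH)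
Conditions: DIBAL-H, CH2Cl2, −78 °C
Reagents that add atoms: none
Why: DIBAL-H reduction of the ester at low temperature, where the epoxides and the alkenyl bromide should be inert.

**Step 23**
Reactants: 31 2-bromoallylic alcohol
Product: 32 allylic bromide (6-OH)
Conditions: NBS, Me2S, CH2Cl2, −20 → 0 °C
Reagents that add atoms: N-bromosuccinimide, BrN1C(=O)CCC1=O
Why: Corey–Kim halogenation: only the allylic alkoxysulfonium ion is displaced by bromide, while the saturated primary one reverts to the alcohol on work-up.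

**Step 24**
Reactants: 32 allylic bromide
Product: 33 C6 aldehyde
Conditions: Dess–Martin periodinane, NaHCO3, CH2Cl2, 0 °C
Reagents that add atoms: none
Why: Dess–Martin oxidation gives the α-silyloxy aldehyde at C6 without touching the allylic bromide.

**Step 25**
Reactants: 33 C6 aldehyde
Product: 35 ten-membered carbocycle (6-OH; 7-(1-bromovinyl); 5-OTBS; 8-OTBS; three epoxides), via allylchromium species 34 (not isolated)
Conditions: CrCl2 (excess), THF, rt, slow addition (high dilution)
Reagents that add atoms: chromium(II) chloride, Cl[Cr]Cl (chromium only in 34)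
Why: intramolecular Nozaki–Hiyama (Barbier-type) allylation: the allylchromium(III) adds through its γ-carbon C7 in a chair transition state, giving the anti C6-OH/C7 relationship, while Felkin–Anh attack anti to the C5 silyloxy group fixes the aldehyde face; the alkenyl bromide is inert to Cr(II) without nickel.

**Step 26**
Reactants: 35 ten-membered carbocycle
Product: 36 C6 mesylate
Conditions: MsCl, Et3N, DMAP (cat.), CH2Cl2, 0 °C
Reagents that add atoms: methanesulfonyl chloride, CS(=O)(=O)Cl
Why: sulfonylation of the new secondary alcohol prepares C6 for inversion.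

**Step 27**
Reactants: 36 C6 mesylate
Product: 37 1,10:2,3:4,15:5,6-tetraepoxide 8-ol (7-(1-bromovinyl))
Conditions: TBAF, THF, 0 °C → rt
Reagents that add atoms: none
Why: fluoride desilylation frees the C5 alkoxide, which displaces the anti-periplanar C6 mesylate (3-exo-tet, inversion at C6) to give the trans-5,6-epoxide; the same operation frees HO-8.

**Step 28**
Reactants: 37 tetraepoxide 8-ol; 38 angelic acid
Product: 39 8-O-angelate (alkenyl bromide)
Conditions: 38, 2,4,6-Cl3C6H2COCl, Et3N, toluene, rt; then 37, 80 °C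
Reagents that add atoms: none
Why: Yamaguchi esterification through the mixed anhydride should acylate HO-8 with little Z-to-E isomerisation of the angelate.

**Step 29**
Reactants: 39 8-O-angelate (alkenyl bromide)
Product: 40 alkenylboronate (C11–B neopentyl glycol ester)
Conditions: B2nep2, PdCl2(PPh3)2 (cat.), PPh3, KOPh, toluene, 50 °C
Reagents that add atoms: bis(neopentyl glycolato)diboron, CC1(C)COB(OC1)B1OCC(C)(C)CO1
Why: Miyaura borylation (oxidative addition into the alkenyl C–Br bond, phenoxide-assisted transmetalation, reductive elimination); no epoxide is allylic to the alkene, so π-allyl ionisation is not possible.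

**Step 30**
Reactants: 40 alkenylboronate; 41 carbon dioxide
Product: 44 CNP0594916.1 (8-angeloyloxy-1,10:2,3:4,15-triepoxy-5-hydroxygermacr-11(13)-en-12,6-olide), via potassium carboxylate 42 (not isolated), via epoxy acid 43 (not isolated)
Conditions: (IPr)CuCl (cat.), KOtBu, CO2 (1 atm), THF, 60 °C; then aq. NaH2PO4 (pH ≈ 4.5), rt
Reagents that add atoms: potassium tert-butoxide, CC(C)(C)[O-].[K+] (potassium only in 42)
Why: Proposed new method: alkoxide-activated transmetalation of the alkenyl–boron bond of 40 to (IPr)Cu gives an alkenylcopper that inserts CO2 (C11–C12 bond) and is released as potassium acrylate 42; this carboxylate, or the acid 43 after buffered protonation, attacks C6 of the neighbouring trans-5,6-epoxide from the back (O–C6 bond), so the lactone closes 5-exo-tet while the epoxide oxygen stays on C5 as the free hydroxyl. The closest known reaction types are the Cu(I)–NHC-catalysed carboxylation of alkenylboronic esters with CO2 and the spontaneous lactonisation of γ,δ-epoxy carboxylic acids; joining them in one flask on a polyepoxide is the new part. The only new stereocentre is C6, set by stereospecific SN2 inversion of the (5S,6R)-epoxide, which gives the trans-fused lactone with O-6 anti to HO-5; C5 keeps its configuration. The step needs site selectivity among four epoxides and C6-over-C5 regioselectivity: only the 5,6-epoxide lies γ,δ to the carboxylate, attack at C5 would be 6-endo and is hindered by the fully substituted C4, and the weakly acidic buffered work-up should leave the 1,10-, 2,3- and 4,15-epoxides alone. The angelate should survive because tert-butoxide is held as the boronate complex and as tert-butyl carbonate under CO2, and any C5 alkoxide formed before work-up is masked as its carbonate, which should suppress Payne migration towards the 4,15-epoxide.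

**Compound list**
1 | L-arabitol | OC[C@H](O)C(O)[C@@H](O)CO | starting material
2 | 1,2:4,5-di-O-isopropylidene-L-arabitol | CC1(C)OC[C@H](O1)C(O)[C@@H]1COC(C)(C)O1 | intermediate
3 | bis[(4S)-2,2-dimethyl-1,3-dioxolan-4-yl]methanone | CC1(C)OC[C@H](O1)C(=O)[C@@H]1COC(C)(C)O1 | intermediate
4 | (4R,4'R)-4,4'-(ethene-1,1-diyl)bis(2,2-dimethyl-1,3-dioxolane) | CC1(C)OC[C@H](O1)C(=C)[C@@H]1COC(C)(C)O1 | intermediate
5 | (2R)-3-[(4R)-2,2-dimethyl-1,3-dioxolan-4-yl]but-3-ene-1,2-diol | CC1(C)OC[C@H](O1)C(=C)[C@@H](O)CO | intermediate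
6 | dibutylstannylene acetal of 5 | CC1(C)OC[C@H](O1)C(=C)[C@@H]1CO[Sn](CCCC)(CCCC)O1 | intermediate (not isolated)
7 | primary PMB ether of 5 | CC1(C)OC[C@H](O1)C(=C)[C@@H](O)COCc1ccc(OC)cc1 | intermediate
8 | TBS ether of 7 | CC1(C)OC[C@H](O1)C(=C)[C@@H](O[Si](C)(C)C(C)(C)C)COCc1ccc(OC)cc1 | intermediate
9 | (2R,4R)-4-(TBSO)-5-(PMBO)-3-methylenepentane-1,2-diol | OC[C@H](O)C(=C)[C@@H](O[Si](C)(C)C(C)(C)C)COCc1ccc(OC)cc1 | intermediate (not isolated)
10 | 4-methoxybenzylidene acetal of 9 (acetal carbon unassigned) | COc1ccc(cc1)C1OC[C@H](O1)C(=C)[C@@H](O[Si](C)(C)C(C)(C)C)COCc1ccc(OC)cc1 | intermediate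
11 | (2R,4R)-4-(TBSO)-2,5-bis(PMBO)-3-methylenepentan-1-ol | OC[C@H](OCc1ccc(OC)cc1)C(=C)[C@@H](O[Si](C)(C)C(C)(C)C)COCc1ccc(OC)cc1 | intermediate
12 | (2R,4R)-4-(TBSO)-2,5-bis(PMBO)-3-methylenepentanal | O=C[C@H](OCc1ccc(OC)cc1)C(=C)[C@@H](O[Si](C)(C)C(C)(C)C)COCc1ccc(OC)cc1 | intermediate
13 | (S)-epichlorohydrin | ClC[C@@H]1CO1 | starting material
14 | (S)-1-chloro-5-(trimethylsilyl)pent-4-yn-2-ol | ClC[C@@H](O)CC#C[Si](C)(C)C | intermediate
15 | (S)-trimethyl[3-(oxiran-2-yl)prop-1-yn-1-yl]silane | C1O[C@H]1CC#C[Si](C)(C)C | intermediate (not isolated)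
16 | (S)-6-(trimethylsilyl)hex-1-en-5-yn-3-ol | C=C[C@@H](O)CC#C[Si](C)(C)C | intermediate (not isolated)
17 | (S)-hex-1-en-5-yn-3-ol | C=C[C@@H](O)CC#C | intermediate
18 | (S)-tert-butyl(hex-1-en-5-yn-3-yloxy)dimethylsilane | C=C[C@@H](O[Si](C)(C)C(C)(C)C)CC#C | intermediate
19 | (S,E)-alkenyl(dimethyl)alane | C=C[C@@H](O[Si](C)(C)C(C)(C)C)C/C(C)=C/[Al](C)C | intermediate (not isolated)
20 | (S,E)-tert-butyl[(6-iodo-5-methylhexa-1,5-dien-3-yl)oxy]dimethylsilane | C=C[C@@H](O[Si](C)(C)C(C)(C)C)C/C(C)=C/I | intermediate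
21 | (S,E)-alkenyllithium from 20 | C=C[C@@H](O[Si](C)(C)C(C)(C)C)C/C(C)=C/[Li] | intermediate (not isolated)
22 | coupled allylic alcohol (2-OH; 3-OPMB; 6-OPMB; 5-OTBS; 8-OTBS) | C=C[C@@H](O[Si](C)(C)C(C)(C)C)C/C(C)=C/[C@@H](O)[C@H](OCc1ccc(OC)cc1)C(=C)[C@@H](O[Si](C)(C)C(C)(C)C)COCc1ccc(OC)cc1 | intermediate
23 | 1,10-epoxy alcohol | C=C[C@@H](O[Si](C)(C)C(C)(C)C)C[C@@]1(C)O[C@@H]1[C@@H](O)[C@H](OCc1ccc(OC)cc1)C(=C)[C@@H](O[Si](C)(C)C(C)(C)C)COCc1ccc(OC)cc1 | intermediate
24 | C2 mesylate | C=C[C@@H](O[Si](C)(C)C(C)(C)C)C[C@@]1(C)O[C@@H]1[C@@H](OS(C)(=O)=O)[C@H](OCc1ccc(OC)cc1)C(=C)[C@@H](O[Si](C)(C)C(C)(C)C)COCc1ccc(OC)cc1 | intermediate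
25 | 3,6-diol (2-OMs) | C=C[C@@H](O[Si](C)(C)C(C)(C)C)C[C@@]1(C)O[C@@H]1[C@@H](OS(C)(=O)=O)[C@H](O)C(=C)[C@@H](O[Si](C)(C)C(C)(C)C)CO | intermediate
26 | 1,10:4,15-diepoxide (3-OH; 2-OMs) | C=C[C@@H](O[Si](C)(C)C(C)(C)C)C[C@@]1(C)O[C@@H]1[C@@H](OS(C)(=O)=O)[C@H](O)[C@]1(CO1)[C@@H](O[Si](C)(C)C(C)(C)C)CO | intermediate
27 | 1,10:2,3:4,15-triepoxide (6-OH) | C=C[C@@H](O[Si](C)(C)C(C)(C)C)C[C@@]1(C)O[C@@H]1[C@@H]1O[C@@H]1[C@]1(CO1)[C@@H](O[Si](C)(C)C(C)(C)C)CO | intermediate
28 | secondary ozonide of 27 (ring carbon unassigned) | C1OC(OO1)[C@@H](O[Si](C)(C)C(C)(C)C)C[C@@]1(C)O[C@@H]1[C@@H]1O[C@@H]1[C@]1(CO1)[C@@H](O[Si](C)(C)C(C)(C)C)CO | intermediate (not isolated)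
29 | C7 aldehyde | O=C[C@@H](O[Si](C)(C)C(C)(C)C)C[C@@]1(C)O[C@@H]1[C@@H]1O[C@@H]1[C@]1(CO1)[C@@H](O[Si](C)(C)C(C)(C)C)CO | intermediate
30 | ethyl (Z)-2-bromoenoate | CCOC(=O)/C(Br)=C/[C@@H](O[Si](C)(C)C(C)(C)C)C[C@@]1(C)O[C@@H]1[C@@H]1O[C@@H]1[C@]1(CO1)[C@@H](O[Si](C)(C)C(C)(C)C)CO | intermediate
31 | 2-bromoallylic alcohol (13-OH; 6-OH) | OC/C(Br)=C/[C@@H](O[Si](C)(C)C(C)(C)C)C[C@@]1(C)O[C@@H]1[C@@H]1O[C@@H]1[C@]1(CO1)[C@@H](O[Si](C)(C)C(C)(C)C)CO | intermediate
32 | allylic bromide (6-OH) | BrC/C(Br)=C/[C@@H](O[Si](C)(C)C(C)(C)C)C[C@@]1(C)O[C@@H]1[C@@H]1O[C@@H]1[C@]1(CO1)[C@@H](O[Si](C)(C)C(C)(C)C)CO | intermediate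
33 | C6 aldehyde | BrC/C(Br)=C/[C@@H](O[Si](C)(C)C(C)(C)C)C[C@@]1(C)O[C@@H]1[C@@H]1O[C@@H]1[C@]1(CO1)[C@@H](O[Si](C)(C)C(C)(C)C)C=O | intermediate
34 | allylchromium(III) species | Cl[Cr](Cl)C/C(Br)=C/[C@@H](O[Si](C)(C)C(C)(C)C)C[C@@]1(C)O[C@@H]1[C@@H]1O[C@@H]1[C@]1(CO1)[C@@H](O[Si](C)(C)C(C)(C)C)C=O | intermediate (not isolated)
35 | ten-membered carbocycle (6-OH; 7-(1-bromovinyl)) | C=C(Br)[C@@H]1[C@@H](O[Si](C)(C)C(C)(C)C)C[C@@]2(C)O[C@@H]2[C@@H]2O[C@@H]2[C@]2(CO2)[C@@H](O[Si](C)(C)C(C)(C)C)[C@H]1O | intermediate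
36 | C6 mesylate | C=C(Br)[C@@H]1[C@@H](O[Si](C)(C)C(C)(C)C)C[C@@]2(C)O[C@@H]2[C@@H]2O[C@@H]2[C@]2(CO2)[C@@H](O[Si](C)(C)C(C)(C)C)[C@H]1OS(C)(=O)=O | intermediate
37 | tetraepoxide 8-ol | C=C(Br)[C@@H]1[C@@H](O)C[C@@]2(C)O[C@@H]2[C@@H]2O[C@@H]2[C@]2(CO2)[C@H]2O[C@H]12 | intermediate
38 | angelic acid | OC(=O)/C(C)=C\C | starting material
39 | 8-O-angelate (alkenyl bromide) | C=C(Br)[C@@H]1[C@@H](OC(=O)/C(C)=C\C)C[C@@]2(C)O[C@@H]2[C@@H]2O[C@@H]2[C@]2(CO2)[C@H]2O[C@H]12 | intermediate
40 | alkenylboronate | C=C(B3OCC(C)(C)CO3)[C@@H]1[C@@H](OC(=O)/C(C)=C\C)C[C@@]2(C)O[C@@H]2[C@@H]2O[C@@H]2[C@]2(CO2)[C@H]2O[C@H]12 | intermediate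
41 | carbon dioxide | O=C=O | starting material
42 | potassium carboxylate | C=C(C(=O)[O-])[C@@H]1[C@@H](OC(=O)/C(C)=C\C)C[C@@]2(C)O[C@@H]2[C@@H]2O[C@@H]2[C@]2(CO2)[C@H]2O[C@H]12.[K+] | intermediate (not isolated)
43 | epoxy acid | C=C(C(=O)O)[C@@H]1[C@@H](OC(=O)/C(C)=C\C)C[C@@]2(C)O[C@@H]2[C@@H]2O[C@@H]2[C@]2(CO2)[C@H]2O[C@H]12 | intermediate (not isolated)
44 | CNP0594916.1 | C=C1C(=O)O[C@H]2[C@H]1[C@@H](OC(=O)/C(C)=C\C)C[C@@]1(C)O[C@@H]1[C@@H]1O[C@@H]1[C@]1(CO1)[C@H]2O | target

**Totals**
Total steps: 30. Longest linear sequence: 26 (steps 1–9 and 14–30).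

**Three steps most likely to fail**

Step 30 (proposed new method). The boron-to-copper transmetalation may stall or end in protodeboronation, and the basic medium may cleave or isomerise the angelate or open an epoxide through a transient alkoxide. The fallback sets out from 39 and uses known chemistry only. Palladium-catalysed alkoxycarbonylation of the alkenyl bromide with CO and 2-(trimethylsilyl)ethanol (Pd(PPh3)4, Et3N, DMF, 60 °C) would give the 2-(trimethylsilyl)ethyl acrylate F1. Fluoride-induced fragmentation of this ester (TBAF buffered with AcOH, THF, 0 °C) would release the epoxy acid 43, which lactonises by the known γ,δ-epoxy-acid closure. The fallback comes back at 44.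

Step 25. The substrate-controlled ring closure may show poor facial selectivity at the aldehyde (C6/C7 diastereomers), and the long exposure to Cr(III) under high dilution may favour oligomers. The fallback sets out from 33 and changes the control element from substrate to catalyst: a catalytic asymmetric chromium-mediated 2-haloallylation (Cr(III) salt with a chiral sulfonamide ligand, Mn as terminal reductant, cobalt phthalocyanine, Cp2ZrCl2, 2,6-lutidine, MeCN, slow addition), with the ligand enantiomer chosen to reinforce Felkin–Anh attack. It comes back at 35; no new compound is made on this way (F0).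

Step 14. Chelation control may erode through competing non-chelated (Felkin–Anh) addition or through enolisation of the β,γ-unsaturated aldehyde, giving C2 epimers that would end in the wrong 1,10- and 2,3-epoxides. The fallback sets out from 20 and 12 and sets C2 by reduction instead of addition. Nozaki–Hiyama–Kishi coupling (CrCl2, NiCl2 cat., DMSO/THF) would give the C2-epimeric allylic alcohols F2, and Dess–Martin oxidation would give the enone F3. Felkin–Anh-controlled 1,2-reduction with K-Selectride (THF, −78 °C; the β,β-disubstituted enone resists conjugate reduction) should then deliver the 2,3-syn alcohol. It comes back at 22.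

**Further compounds**
F1 | step 30 | 2-(trimethylsilyl)ethyl acrylate of the 8-O-angeloyl tetraepoxide | C=C(C(=O)OCC[Si](C)(C)C)[C@@H]1[C@@H](OC(=O)/C(C)=C\C)C[C@@]2(C)O[C@@H]2[C@@H]2O[C@@H]2[C@]2(CO2)[C@H]2O[C@H]12
F0 | step 25 | none | none
F2 | step 14 | C2-epimeric allylic alcohols (22 and its C2 epimer) | C=C[C@@H](O[Si](C)(C)C(C)(C)C)C/C(C)=C/C(O)[C@H](OCc1ccc(OC)cc1)C(=C)[C@@H](O[Si](C)(C)C(C)(C)C)COCc1ccc(OC)cc1
F3 | step 14 | C2 enone | C=C[C@@H](O[Si](C)(C)C(C)(C)C)C/C(C)=C/C(=O)[C@H](OCc1ccc(OC)cc1)C(=C)[C@@H](O[Si](C)(C)C(C)(C)C)COCc1ccc(OC)cc1
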